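| setting | east | south-east | south | flask |
|---|---|---|---|---|
| substrate | 0.0020 M | 0.0020 M | 0.0020 M | 0.0020 M |
| partner | 2.4 mM | 2.4 mM | 1.2 mM | 2.40 mM |
| free catalyst | 5 µM | 7.5 µM | 10 µM | 10 µM |
| remark | run made earlier | run made earlier | run made earlier |  |

| run | time / s | product / % |
|---|---|---|
| east | 15.0 | 7.4 |
| east | 30.0 | 12.0 |
| east | 50.0 | 16.3 |
| east | 60.0 | 17.0 |
| east | 80.0 | 15.1 |
| east | 90.0 | 17.2 |
| east | 120 | 15.1 |
| south-east | 15.0 | 11.0 |
| south-east | 30.0 | 18.3 |
| south-east | 50.0 | 20.5 |
| south-east | 60.0 | 20.6 |
| south-east | 80.0 | 23.4 |
| south-east | 90.0 | 23.6 |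
| south-east | 120 | 23.2 |
| south | 25.0 | 13.9 |
| south | 50.0 | 16.3 |
| south | 80.0 | 17.5 |
| south | 90.0 | 15.7 |
| south | 120 | 19.9 |

(scatter of a reading: 1 percentage point)



* apparent order in free catalyst when 10 % of the substrate are converted (percent change of the rate of making product for one percent more free catalyst charged)
* factor on the rate of making product when 10 % of the substrate are converted if partner is charged twice over

- From 80.0 s on, the readings averaged 15.8 % product in the east run and 23.4 % in the south-east run, so the turnovers per catalyst charged, T, read 63.2 and 62.4.
- My bench rule took T as constant, with the plateau proportional to catalyst, and it put the plateau of the flask at 31.2 %.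
- The border showed in the south run: with half the flask's partner it read 17.7 %, so T was 35.4, and, counting one partner per product, the south-east plateau reading came to a share 0.195 of its partner.
- I assumed that partner went either into product, one for one, or some other way, and defined the partner odds o, the plateau product per partner lost otherwise. The runs read 0.152 and 0.242.
- Scaling o with catalyst at fixed partner gave the flask 0.313, hence a plateau of 28.6 %, lower than the rule.
- The south run read o = 0.418; I took the rate of making product to go as partner to the power n and the other loss as partner itself, so that o goes as partner to the power n less one, which gave n = 0.582.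
- With rate proportional to catalyst times partner to the n, and 0.349 of the partner reckoned gone at the asked conversion, I reckoned an order in free catalyst of 1.24 and a factor for doubled partner of 1.66.
- The forecast said 1.45 for the order and 1.7 for the factor, on the ground “So the catalyst dies during the run”.
- The flask gave an order of 1.2 and a factor of 1.33, against my 1.24 and 1.66, so my factor was higher than the flask's; its product per decomposed reagent at 20.0 min was 0.296, against my o of 0.313.

    substrate + free catalyst → catalyst intermediate A (k = 4300 M⁻¹ s⁻¹)
    catalyst intermediate A ⇌ catalyst intermediate B (K = 3.10, k = 7.30 s⁻¹)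
    partner + catalyst intermediate B ⇌ catalyst intermediate C (K = 240 M⁻¹, k = 5500 M⁻¹ s⁻¹)
    catalyst intermediate C ⇌ catalyst intermediate D (K = 7.60, k = 61.0 s⁻¹)
    catalyst intermediate D ⇌ free catalyst + product (K = 5.80 × 10⁻⁴ M, k = 210 s⁻¹)
    partner → decomposed reagent (k = 0.0450 s⁻¹)

- In the flask, the passing of partner into decomposed reagent ran beside the catalytic steps while partner lasted: by 1.00 min it had behind it 98 % of its turnover up to 2.00 min, with partner at 2.52 % of its charge and product at 26.4 % of the substrate charged. By 2.00 min partner, the limiting reagent, stood at 0.0452 % of its charge, catalyst intermediate B held 75.5 % of the catalyst and catalyst intermediate A 24.4 %, and product stood at 27.4 % with 72 % of the substrate left.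

The data were generated by integration with constants of no real substance.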